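The pitfall in this flask is the tidy answer: a conformer pool gives a split that is easy to compute, while a second-order loss stands outside that split.

| setting | zeta | theta | delta | alpha |
|---|---|---|---|---|
| starting material | 15 mM | 15 mM | 15 mM | 15 mM |
| other conformer | 15.0 mM | 15.0 mM | 15.0 mM | 15.0 mM |
| catalyst | 15 µM | 15 µM | 15 µM | 15 µM |
| temperature | 20 °C | 0 °C | −20 °C | 40 °C |
| time | 2.0 min | 2.0 min | 2.0 min | 2.0 min |

    starting material ⇌ other conformer (K1 = 1.1, k1 = 0.070 s⁻¹, Ea1 = 68.0 kJ mol⁻¹, ΔH1 = −38.0 kJ mol⁻¹)
    starting material + catalyst → catalyst + target (k2 = 3900 M⁻¹ s⁻¹, Ea2 = 13.0 kJ mol⁻¹)
    catalyst + other conformer → catalyst + isomer of the product A (k3 = 9900 M⁻¹ s⁻¹, Ea3 = 21.0 kJ mol⁻¹)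
    target + catalyst ⇌ isomer of the product B + catalyst, rate k4*[catalyst]*[target] forward; the back reaction follows from the equilibrium constant (K4 = 0.70, k4 = 2100 M⁻¹ s⁻¹, Ea4 = 35.0 kJ mol⁻¹, ΔH4 = −62.0 kJ mol⁻¹)
    starting material + target → side product (k5 = 0.66 M⁻¹ s⁻¹, Ea5 = 43.0 kJ mol⁻¹)
    (constants at −20 °C)

- percentages count the starting material that a species holds: one side product counts as two
- all constants are for −20 °C and move with temperature by the activation energies and enthalpies
- in a conversion other conformer counts as not yet reacted

* the flask that comes out highest in amount of target, in percent of the starting material and other conformer together charged, or "all alike" when all lie within 1.5 percentage points (zeta / theta / delta / alpha / all alike)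
* target at the end, in percent of the starting material and other conformer together charged, zeta
* target at the end, in percent of the starting material and other conformer together charged, theta
* target at the end, in percent of the starting material and other conformer together charged, delta
* target at the end, in percent of the starting material and other conformer together charged, alpha

Every amount below is a fraction of the combined charge of starting material and other conformer. Two chemists dispute which flask wins.

The first holds the pool view, the Curtin–Hammett case. The conformers exchange, so the two catalysed channels share the charge in the ratio ρ: the exchange constant times the rate constant of the other-conformer channel over that of the target channel. Target is then one over one plus ρ. The symmetric case, ρ equal to one, is the zero of this scale. In theta ρ is 0.983, so half goes to target. In alpha ρ is 0.182, which gives 84.6 %. The first chemist bets on alpha.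

The second holds the ceiling view. Target is made in proportion to the catalyst and the starting material. It is eaten in proportion to the starting material and to target itself. The starting material cancels in the ratio of loss to making, which is S times the target fraction. Here S, the loss number, is the side-reaction constant times the combined charge, over the making constant times the catalyst, a dimensionless ratio of rates that changes with the loading. At the reference temperature it is 0.338. In alpha it is 5.19. Leaving the isomer step aside, target stops climbing at one over S, which in alpha is 19.3 %, lower than the pool's figure.

I side with the second chemist. My own blend says that one over target equals one plus ρ plus S, which returns either view when the other term is small. In theta S is 0.961, close to ρ. The blend gives 34.0 % for theta and 15.7 % for alpha. For zeta, ρ is 0.399 and S is 2.37, giving 26.6 %. For delta, ρ is 2.79, giving 24.2 %. That last figure is my weakest, since the exchange there is slower than the catalysed loss of other conformer. My winner is theta.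

The forecast takes the second side with numbers of its own, not those of my blend. It names theta, with 30.4 % for zeta, 34.9 % for theta, 19.6 % for delta and 18.2 % for alpha. Its grounds: “These opposing effects put the optimum near 0 °C”.

The simulation gives theta, with 30.4 % for zeta, 34.9 % for theta, 19.4 % for delta and 18.1 % for alpha. The forecast stands on the winner and on each number, and the pool view loses.

The side reaction is the main reason alpha falls short. With that step struck out, target in alpha stands at 84.4 % instead of 18.1 %, beside the pool figure of 84.6 %. That struck-out run is the region where the first chemist is right. With that step taken away, the answer to which flask wins turns, and the forecast's theta no longer stands.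

Take a neighbour flask, the same as theta but run at 15 °C. There S is 1.91 and ρ is 0.494, so the blend gives 29.4 %. The computed target is 33.1 %.

The constants used here were drawn at random within sensible limits; the result is computed.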